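**Plan**

- Cuts, in retrosynthetic order: the acid is traced to a δ-lactone across O7/C8, then C6–prenyl, C6–CH2(cyclobutyl), the C8–benzylic bond together with the O7–acyl bond, C3–C4 of ring B, and O1–C2.
- Enabling feature: in ring B the C4 ketone is bonded to C3, a CH that carries only a methyl group and the O1-bound C2. C3–C4 can therefore come from adding the formyl C–H of an O-(but-3-en-2-yl) salicylaldehyde across its own vinyl group under carbene catalysis.
- Forward order: ring A is bought; ring B closes by hydroacylation; iodine marks C6; the lactone ring is annulated onto C8/O7; the pinene-derived cyclobutylmethyl group is coupled to C6; the lactone is opened; C6 is prenylated with dearomatisation of ring A.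
- Stereochemistry: C2 from (S)-but-3-en-2-ol with Mitsunobu inversion; C3 by equilibration to trans; the benzylic centre from a chiral triazolium carbene; both cyclobutane centres from (1S,5S)-α-pinene; C6 from a chiral palladium catalyst.

Key step: step 3

Remark: the target is handled as the C5-enol/C7-ketone tautomer drawn in its SMILES; the catalyst antipodes named in steps 7 and 15 are working assignments from the usual models, and the opposite antipodes are equally available.

**Route**

Step 1
Reactants: 1 2,4,6-trihydroxybenzaldehyde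
Product: 2 2-hydroxy-4,6-bis(methoxymethoxy)benzaldehyde
Conditions: MOMCl (2.2 equiv), iPr2NEt, CH2Cl2, 0 °C to rt
Reagents that add atoms: chloromethyl methyl ether, COCCl
Why: Williamson-type O-alkylation with the chloromethyl ether takes the para hydroxyl and one ortho hydroxyl and stops there, because the last ortho hydroxyl is held in a hydrogen bond to the formyl oxygen and is much less nucleophilic.

Step 2
Reactants: 2 2-hydroxy-4,6-bis(methoxymethoxy)benzaldehyde; 3 (S)-but-3-en-2-ol
Product: 4 2-[(2R)-but-3-en-2-yloxy]-4,6-bis(methoxymethoxy)benzaldehyde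
Conditions: PPh3, DIAD, THF, 0 °C to rt
Reagents that add atoms: none
Why: Mitsunobu etherification, in which the acidic chelated phenol displaces the phosphonium-activated secondary allylic carbinol by SN2 with inversion, so that (S)-3 gives the (R)-configured ether carbon that becomes C2.

Step 3
Reactants: 4 2-[(2R)-but-3-en-2-yloxy]-4,6-bis(methoxymethoxy)benzaldehyde
Product: 5 (2R,3R)-5,7-bis(methoxymethoxy)-2,3-dimethylchroman-4-one (trans)
Conditions: 3-(2,4,6-trimethylphenyl)-5,6,7,8-tetrahydro-4H-cyclohepta[d][1,3]thiazol-3-ium perchlorate (20 mol%), DBU (40 mol%), 1,4-dioxane, 120 °C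
Reagents that add atoms: none
Why: The carbene freed from the thiazolium salt by DBU adds to the formyl group of 4 and a proton shift gives the nucleophilic enaminol (Breslow-type intermediate), whose O–H hydrogen is delivered to the terminal CH2 of the tethered vinyl group while its carbinol carbon bonds to the internal alkene carbon in one concerted, Conia-ene-like transition state; collapse of the resulting alkoxide expels the carbene and leaves the C4 ketone. The closest known reaction is the carbene-catalysed intramolecular hydroacylation of unactivated alkenes in 2-allyloxybenzaldehydes, which gives 3-methylchroman-4-ones. Ring B closes in the 6-exo-trig mode, the new bond being C3–C4 and the former alkene terminus becoming the C3 methyl group. C2 is not touched and keeps the R configuration from step 2, whereas the new centre C3 is set under thermodynamic control, DBU equilibrating it through the enol so that the 3-methyl group ends up trans to the 2-methyl group (both pseudo-equatorial, 2R,3R). The step needs chemoselectivity for the tethered alkene over benzoin coupling and regioselectivity for the internal alkene carbon: the two ortho oxygen substituents hinder intermolecular aldehyde coupling, and the short O–CH(CH3)–CH= tether lets only the internal carbon reach the carbinol carbon while the hydrogen passes to the terminus. The acetal protecting groups are inert to carbene and amidine base, and the temperature is kept at the lowest that sustains turnover so that the aryl butenyl ether does not rearrange and ring B does not reopen.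

Step 4
Reactants: 5 (2R,3R)-5,7-bis(methoxymethoxy)-2,3-dimethylchroman-4-one
Product: 6 (2R,3R)-5-hydroxy-7-(methoxymethoxy)-2,3-dimethylchroman-4-one
Conditions: HCl (cat.), MeOH, 0 °C to rt, stopped at mono-cleavage
Reagents that add atoms: none
Why: Acid-catalysed acetal methanolysis cleaves the methoxymethyl ether peri to the C4 carbonyl first, since its departure is assisted by the neighbouring carbonyl oxygen and the freed hydroxyl is at once locked in a hydrogen bond to O4, so the C7 acetal should survive (chemoselective deprotection).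

Step 5
Reactants: 6 (2R,3R)-5-hydroxy-7-(methoxymethoxy)-2,3-dimethylchroman-4-one
Product: 7 (2R,3R)-5-hydroxy-6-iodo-7-(methoxymethoxy)-2,3-dimethylchroman-4-one
Conditions: benzyltrimethylammonium dichloroiodate (1.05 equiv), CaCO3, CH2Cl2/MeOH, rt
Reagents that add atoms: benzyltrimethylammonium dichloroiodate, C[N+](C)(C)Cc1ccccc1.Cl[I-]Cl
Why: Electrophilic aromatic iodination directed ortho to the free, hydrogen-bonded C5 hydroxyl places iodine on C6 rather than C8, as is usual for 5-hydroxy-7-alkoxy flavonoids with dichloroiodate, and the CaCO3 buffer protects the remaining acetal.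

Step 6
Reactants: 7 (2R,3R)-5-hydroxy-6-iodo-7-(methoxymethoxy)-2,3-dimethylchroman-4-one
Product: 8 (2R,3R)-5,7-dihydroxy-6-iodo-2,3-dimethylchroman-4-one
Conditions: ZnBr2, n-PrSH, CH2Cl2, 0 °C
Reagents that add atoms: none
Why: Lewis acid-promoted transfer of the methoxymethyl group to the thiol (acetal exchange) frees the C7 hydroxyl within minutes at 0 °C, without the strong protic acid that could protodeiodinate C6.

Step 7
Reactants: 8 (2R,3R)-5,7-dihydroxy-6-iodo-2,3-dimethylchroman-4-one; 9 (E)-cinnamaldehyde
Product: 10 (2R,3R,10S)-5-hydroxy-6-iodo-2,3-dimethyl-10-phenyl-2,3,9,10-tetrahydro-4H,8H-pyrano[2,3-f]chromene-4,8-dione (ring B: O1, C2, C3, C4; δ-lactone: O7, C8, C9, C10)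
Conditions: 9 (1.5 equiv), (5aS,10bR)-2-mesityl-5a,10b-dihydro-4H,6H-indeno[2,1-b][1,2,4]triazolo[4,3-d][1,4]oxazin-2-ium chloride (10 mol%), 3,3',5,5'-tetra-tert-butyldiphenoquinone (1.2 equiv), iPr2NEt, toluene, rt
Reagents that add atoms: none
Why: Oxidative carbene catalysis turns 9 into an α,β-unsaturated acyl azolium, to whose β-carbon the only free ring carbon, C8, adds (Michael addition of the vinylogous-acid enol), after which O7 is acylated and closes the δ-lactone; the fused aminoindanol backbone of the triazolium blocks one face of the acyl azolium, so the benzylic centre is set as S by the catalyst and not by the distant C2/C3 centres.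

Step 8
Reactants: 11 (1S,5S)-(−)-α-pinene
Product: 12 (1S,5S)-(−)-verbenone, (1S,5S)-4,6,6-trimethylbicyclo[3.1.1]hept-3-en-2-one
Conditions: t-BuOOH, Cr(CO)6 (cat.), MeCN, reflux
Reagents that add atoms: tert-butyl hydroperoxide, CC(C)(C)OO
Why: Chromium-catalysed allylic oxidation with tert-butyl hydroperoxide converts the ring CH2 next to the trisubstituted alkene into the enone carbonyl and does not involve either bridgehead stereocentre.

Step 9
Reactants: 12 (1S,5S)-(−)-verbenone
Product: 13 (1S,3R)-3-acetyl-2,2-dimethylcyclobutane-1-carboxylic acid (cis)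
Conditions: RuCl3·xH2O (cat.), NaIO4, CCl4/MeCN/H2O, rt
Reagents that add atoms: sodium periodate, [Na+].[O-]I(=O)(=O)=O; water, O
Why: RuO4 generated in situ from RuCl3 and NaIO4 cleaves the enone C=C bond and the α-keto acid formed loses CO2 (oxidative cleavage), which gives the cis keto acid with both pinene bridgeheads intact as the two ring stereocentres.

Step 10
Reactants: 13 (1S,3R)-3-acetyl-2,2-dimethylcyclobutane-1-carboxylic acid
Product: 14 (1S,3S)-2,2-dimethyl-3-(prop-1-en-2-yl)cyclobutane-1-carboxylic acid
Conditions: Ph3PCH3Br (2.5 equiv), KOtBu (2.4 equiv), THF, 0 °C to rt; acidic work-up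
Reagents that add atoms: methyltriphenylphosphonium bromide, C[P+](c1ccccc1)(c1ccccc1)c1ccccc1.[Br-]
Why: Wittig methylenation of the methyl ketone with excess ylide, the first equivalent of base merely forming the carboxylate, which removes any risk of epimerisation next to the carboxyl group, while addition to the ketone at low temperature should outpace deprotonation of the hindered ring C–H beside it.

Step 11
Reactants: 14 (1S,3S)-2,2-dimethyl-3-(prop-1-en-2-yl)cyclobutane-1-carboxylic acid
Product: 15 [(1S,3S)-2,2-dimethyl-3-(prop-1-en-2-yl)cyclobutyl]methanol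
Conditions: LiAlH4, Et2O, 0 °C to rt
Reagents that add atoms: none
Why: Hydride reduction with LiAlH4 takes the carboxylic acid to the primary alcohol and leaves the isolated 1,1-disubstituted alkene alone.

Step 12
Reactants: 15 [(1S,3S)-2,2-dimethyl-3-(prop-1-en-2-yl)cyclobutyl]methanol
Product: 16 (1S,3S)-1-(iodomethyl)-2,2-dimethyl-3-(prop-1-en-2-yl)cyclobutane
Conditions: I2, PPh3, imidazole, CH2Cl2, 0 °C
Reagents that add atoms: iodine, II
Why: Appel iodination replaces the primary hydroxyl by iodide through SN2 at the CH2 group, one carbon away from the nearest stereocentre.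

Step 13
Reactants: 10 (2R,3R,10S)-5-hydroxy-6-iodo-2,3-dimethyl-10-phenyl-2,3,9,10-tetrahydro-4H,8H-pyrano[2,3-f]chromene-4,8-dione; 16 (1S,3S)-1-(iodomethyl)-2,2-dimethyl-3-(prop-1-en-2-yl)cyclobutane
Product: 18 (2R,3R,10S)-6-{[(1R,3S)-2,2-dimethyl-3-(prop-1-en-2-yl)cyclobutyl]methyl}-5-hydroxy-2,3-dimethyl-10-phenyl-2,3,9,10-tetrahydro-4H,8H-pyrano[2,3-f]chromene-4,8-dione, via alkylzinc iodide 17 (not isolated)
Conditions: 16, Zn dust, LiCl, THF, 40 °C; then 10, Pd(OAc)2 (3 mol%), SPhos (6 mol%), THF, rt to 40 °C
Reagents that add atoms: zinc, [Zn] (carried only by intermediate 17)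
Why: Negishi coupling, in which zinc inserts into the primary C–I bond of 16 (LiCl-assisted) and the SPhos-ligated palladium catalyst joins the alkylzinc to the hindered aryl iodide at C6, a coupling type known to tolerate ketones, esters and free phenols, with the stereocentre β to zinc untouched.

Step 14
Reactants: 18 (2R,3R,10S)-6-{[(1R,3S)-2,2-dimethyl-3-(prop-1-en-2-yl)cyclobutyl]methyl}-5-hydroxy-2,3-dimethyl-10-phenyl-2,3,9,10-tetrahydro-4H,8H-pyrano[2,3-f]chromene-4,8-dione
Product: 19 methyl (3S)-3-[(2R,3R)-6-{[(1R,3S)-2,2-dimethyl-3-(prop-1-en-2-yl)cyclobutyl]methyl}-5,7-dihydroxy-2,3-dimethyl-4-oxochroman-8-yl]-3-phenylpropanoate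
Conditions: NaOMe (1.1 equiv), MeOH, 0 °C; AcOH quench
Reagents that add atoms: sodium methoxide, [Na+].[O-]C
Why: Transesterification by methoxide opens the aryl ester lactone to the methyl ester and liberates the C7 hydroxyl, the opening being driven by formation of the stabilised aryloxide.

Step 15
Reactants: 19 methyl (3S)-3-[(2R,3R)-6-{[(1R,3S)-2,2-dimethyl-3-(prop-1-en-2-yl)cyclobutyl]methyl}-5,7-dihydroxy-2,3-dimethyl-4-oxochroman-8-yl]-3-phenylpropanoate; 20 3-methylbut-2-en-1-yl acetate (prenyl acetate)
Product: 21 methyl (3S)-3-[(2R,3R,6R)-6-{[(1R,3S)-2,2-dimethyl-3-(prop-1-en-2-yl)cyclobutyl]methyl}-5-hydroxy-2,3-dimethyl-6-(3-methylbut-2-en-1-yl)-4,7-dioxo-3,4,6,7-tetrahydro-2H-chromen-8-yl]-3-phenylpropanoate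
Conditions: Pd2(dba)3·CHCl3 (2.5 mol%), (1R,2R)-N,N'-bis[2-(diphenylphosphino)benzoyl]cyclohexane-1,2-diamine (7.5 mol%), Et3N, THF, 0 °C to rt
Reagents that add atoms: none
Why: Proposed new method: a zerovalent palladium complex ionises 20 to a π-prenyl complex, which is attacked at its unsubstituted terminus by C6 of the phloroglucinol-type anion of 19 (Tsuji–Trost allylation), the ring carbon flanked by both hydroxyls and less shielded than C8 with its branched benzylic substituent; O-prenyl ethers re-ionise, so the dearomatised enol-dione is the thermodynamic sink, and the chiral diphosphine pocket is expected to tell apart the two faces of the planar nucleophile, whose flanks (chelated C5–OH against C7–O and the bulky C8 group) differ strongly, and so set C6 as R. The closest known reactions are the achiral palladium-catalysed dearomative prenylation of acylphloroglucinols and the ligand-controlled asymmetric prenylation of oxindoles and dearomative allylation of naphthols.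

Step 16
Reactants: 21 methyl (3S)-3-[(2R,3R,6R)-6-{[(1R,3S)-2,2-dimethyl-3-(prop-1-en-2-yl)cyclobutyl]methyl}-5-hydroxy-2,3-dimethyl-6-(3-methylbut-2-en-1-yl)-4,7-dioxo-3,4,6,7-tetrahydro-2H-chromen-8-yl]-3-phenylpropanoate
Product: 22 (3S)-3-[(2R,3R,6R)-6-{[(1R,3S)-2,2-dimethyl-3-(prop-1-en-2-yl)cyclobutyl]methyl}-5-hydroxy-2,3-dimethyl-6-(3-methylbut-2-en-1-yl)-4,7-dioxo-3,4,6,7-tetrahydro-2H-chromen-8-yl]-3-phenylpropanoic acid (target)
Conditions: LiOH, THF/H2O, 0 °C to rt; then 1 M HCl to pH 3
Reagents that add atoms: lithium hydroxide, [Li+].[OH-]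
Why: Saponification of the methyl ester with LiOH, under which the enol-dione core is present as its delocalised enolate and is therefore protected from reopening of ring B, followed by acidification to the free acid.

**Compound list**

1 | 2,4,6-trihydroxybenzaldehyde | O=Cc1c(O)cc(O)cc1O | starting material
2 | 2-hydroxy-4,6-bis(methoxymethoxy)benzaldehyde | O=Cc1c(O)cc(OCOC)cc1OCOC | intermediate
3 | (S)-but-3-en-2-ol | C[C@H](O)C=C | starting material
4 | 2-[(2R)-but-3-en-2-yloxy]-4,6-bis(methoxymethoxy)benzaldehyde | O=Cc1c(OCOC)cc(OCOC)cc1O[C@H](C)C=C | intermediate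
5 | (2R,3R)-5,7-bis(methoxymethoxy)-2,3-dimethylchroman-4-one | O=C1c2c(OCOC)cc(OCOC)cc2O[C@H](C)[C@H]1C | intermediate
6 | (2R,3R)-5-hydroxy-7-(methoxymethoxy)-2,3-dimethylchroman-4-one | O=C1c2c(O)cc(OCOC)cc2O[C@H](C)[C@H]1C | intermediate
7 | (2R,3R)-5-hydroxy-6-iodo-7-(methoxymethoxy)-2,3-dimethylchroman-4-one | O=C1c2c(O)c(I)c(OCOC)cc2O[C@H](C)[C@H]1C | intermediate
8 | (2R,3R)-5,7-dihydroxy-6-iodo-2,3-dimethylchroman-4-one | O=C1c2c(O)c(I)c(O)cc2O[C@H](C)[C@H]1C | intermediate
9 | (E)-cinnamaldehyde | O=C/C=C/c1ccccc1 | starting material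
10 | (2R,3R,10S)-5-hydroxy-6-iodo-2,3-dimethyl-10-phenyl-2,3,9,10-tetrahydro-4H,8H-pyrano[2,3-f]chromene-4,8-dione | O=C1c2c(O)c(I)c3OC(=O)C[C@@H](c4ccccc4)c3c2O[C@H](C)[C@H]1C | intermediate
11 | (1S,5S)-(−)-α-pinene | CC1=CC[C@H]2C[C@@H]1C2(C)C | starting material
12 | (1S,5S)-(−)-verbenone | CC1=CC(=O)[C@H]2C[C@@H]1C2(C)C | intermediate
13 | (1S,3R)-3-acetyl-2,2-dimethylcyclobutane-1-carboxylic acid | OC(=O)[C@H]1C[C@@H](C(C)=O)C1(C)C | intermediate
14 | (1S,3S)-2,2-dimethyl-3-(prop-1-en-2-yl)cyclobutane-1-carboxylic acid | OC(=O)[C@H]1C[C@@H](C(C)=C)C1(C)C | intermediate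
15 | [(1S,3S)-2,2-dimethyl-3-(prop-1-en-2-yl)cyclobutyl]methanol | OC[C@H]1C[C@@H](C(C)=C)C1(C)C | intermediate
16 | (1S,3S)-1-(iodomethyl)-2,2-dimethyl-3-(prop-1-en-2-yl)cyclobutane | IC[C@H]1C[C@@H](C(C)=C)C1(C)C | intermediate
17 | {[(1S,3S)-2,2-dimethyl-3-(prop-1-en-2-yl)cyclobutyl]methyl}zinc iodide | I[Zn]C[C@H]1C[C@@H](C(C)=C)C1(C)C | intermediate
18 | (2R,3R,10S)-6-{[(1R,3S)-2,2-dimethyl-3-(prop-1-en-2-yl)cyclobutyl]methyl}-5-hydroxy-2,3-dimethyl-10-phenyl-2,3,9,10-tetrahydro-4H,8H-pyrano[2,3-f]chromene-4,8-dione | O=C1c2c(O)c(C[C@H]5C[C@@H](C(C)=C)C5(C)C)c3OC(=O)C[C@@H](c4ccccc4)c3c2O[C@H](C)[C@H]1C | intermediate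
19 | methyl (3S)-3-[(2R,3R)-6-{[(1R,3S)-2,2-dimethyl-3-(prop-1-en-2-yl)cyclobutyl]methyl}-5,7-dihydroxy-2,3-dimethyl-4-oxochroman-8-yl]-3-phenylpropanoate | O=C1c2c(O)c(C[C@H]5C[C@@H](C(C)=C)C5(C)C)c(O)c([C@@H](CC(=O)OC)c4ccccc4)c2O[C@H](C)[C@H]1C | intermediate
20 | 3-methylbut-2-en-1-yl acetate | CC(=O)OCC=C(C)C | starting material
21 | methyl (3S)-3-[(2R,3R,6R)-6-{[(1R,3S)-2,2-dimethyl-3-(prop-1-en-2-yl)cyclobutyl]methyl}-5-hydroxy-2,3-dimethyl-6-(3-methylbut-2-en-1-yl)-4,7-dioxo-3,4,6,7-tetrahydro-2H-chromen-8-yl]-3-phenylpropanoate | C=C(C)[C@@H]1C[C@H](C[C@@]2(CC=C(C)C)C(=O)C([C@@H](CC(=O)OC)c3ccccc3)=C3O[C@H](C)[C@@H](C)C(=O)C3=C2O)C1(C)C | intermediate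
22 | (3S)-3-[(2R,3R,6R)-6-{[(1R,3S)-2,2-dimethyl-3-(prop-1-en-2-yl)cyclobutyl]methyl}-5-hydroxy-2,3-dimethyl-6-(3-methylbut-2-en-1-yl)-4,7-dioxo-3,4,6,7-tetrahydro-2H-chromen-8-yl]-3-phenylpropanoic acid | C=C(C)[C@@H]1C[C@H](C[C@@]2(CC=C(C)C)C(=O)C([C@@H](CC(=O)O)c3ccccc3)=C3O[C@H](C)[C@@H](C)C(=O)C3=C2O)C1(C)C | target

**Step count and risks**

Total steps: 16. Longest linear sequence: 11 steps (steps 1–7 and 13–16, from 1); the cyclobutane branch (steps 8–12, from 11) joins at step 13.

Steps most likely to fail:

1. Step 15 (Proposed new method). The chiral ligand may discriminate poorly between the two faces of C6, since the substrate itself offers no facial bias, or the allyl complex may be intercepted through C8. Fallback with known chemistry: setting out from 19, the prenylation is run without face selection under the established achiral conditions for dearomative prenylation of acylphloroglucinols (Pd(PPh3)4, 20, Et3N, THF). This should give 21 together with its C6 epimer, methyl (3S)-3-[(2R,3R,6S)-6-{[(1R,3S)-2,2-dimethyl-3-(prop-1-en-2-yl)cyclobutyl]methyl}-5-hydroxy-2,3-dimethyl-6-(3-methylbut-2-en-1-yl)-4,7-dioxo-3,4,6,7-tetrahydro-2H-chromen-8-yl]-3-phenylpropanoate F1. The two are diastereomers and would be separated by preparative HPLC, and the route is rejoined at 21.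

2. Step 7. The iodinated hydroxy-ketone ring is only a modest carbon nucleophile, so acyl transfer to O7 without C–C bond formation, or oxidation of the phenol by the quinone, may outrun the annulation; catalyst control of the benzylic centre may also be incomplete. Fallback: setting out from 8 and 9, the C8–C bond is made by iminium catalysis with no oxidant present. α,α-Diphenylprolinol trimethylsilyl ether (the antipode that gives 10S) and benzoic acid in toluene should effect Friedel–Crafts-type conjugate addition of C8 and hemiacetal closure to the lactol (2R,3R,10S)-5,8-dihydroxy-6-iodo-2,3-dimethyl-10-phenyl-2,3,9,10-tetrahydro-4H,8H-pyrano[2,3-f]chromen-4-one F2 (both configurations at the hemiacetal carbon). Oxidation of the lactol with pyridinium chlorochromate, [C5H5NH][CrO3Cl], in CH2Cl2 returns to the route at 10.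

3. Step 3. Formation of the enaminol from the electron-rich, doubly ortho-substituted aldehyde may be slow; at the temperature needed, sigmatropic rearrangement of the aryl butenyl ether and base-induced reversible opening of ring B (with erosion of the C2 configuration) may compete. Fallback: setting out from 4, the same C3–C4 bond is formed through an acyl radical under neutral conditions. Thiol-catalysed radical-chain hydroacylation (tert-dodecanethiol cat., 1,1'-azobis(cyclohexanecarbonitrile), chlorobenzene, 100 °C) should give 6-exo cyclisation and hydrogen transfer to the primary radical. The expected product is 5 mixed with its cis epimer (2R,3S)-5,7-bis(methoxymethoxy)-2,3-dimethylchroman-4-one F3. Brief treatment with Et3N in MeOH at rt then converts the cis epimer into 5 through the enol, where the route is rejoined.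

Further compounds
F1 | step 15 | methyl (3S)-3-[(2R,3R,6S)-6-{[(1R,3S)-2,2-dimethyl-3-(prop-1-en-2-yl)cyclobutyl]methyl}-5-hydroxy-2,3-dimethyl-6-(3-methylbut-2-en-1-yl)-4,7-dioxo-3,4,6,7-tetrahydro-2H-chromen-8-yl]-3-phenylpropanoate | C=C(C)[C@@H]1C[C@H](C[C@]2(CC=C(C)C)C(=O)C([C@@H](CC(=O)OC)c3ccccc3)=C3O[C@H](C)[C@@H](C)C(=O)C3=C2O)C1(C)C
F2 | step 7 | (2R,3R,10S)-5,8-dihydroxy-6-iodo-2,3-dimethyl-10-phenyl-2,3,9,10-tetrahydro-4H,8H-pyrano[2,3-f]chromen-4-one | O=C1c2c(O)c(I)c3OC(O)C[C@@H](c4ccccc4)c3c2O[C@H](C)[C@H]1C
F3 | step 3 | (2R,3S)-5,7-bis(methoxymethoxy)-2,3-dimethylchroman-4-one | O=C1c2c(OCOC)cc(OCOC)cc2O[C@H](C)[C@@H]1C
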